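**Plan**

1. Retrosynthetic cuts, in order: the exocyclic C=C of the enal (tethered olefination between a ring ketone and the hydroxypropyl arm); the side-chain C=C next to CH2OH (ester aldol and elimination with a dienal); the C–CH3 bond of the tertiary carbinol; the bond from the spiro carbon to the CH(CH2CH2CH2OH) carbon of the cyclohexane (ring A); the bond joining the two five-membered rings.
2. Enabling feature: the spiro carbon lies between CH–OH of the cyclopentane (ring B) and C(CH3)OH of ring A. Without the methyl this is a β-hydroxy ketone with a quaternary α-carbon, the product of a semipinacol shift in a 1-(1,2-epoxycyclopentyl)cyclopentanol, so ring A is carried as a cyclopentane and grows to the cyclohexane by a 1,2-shift.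
3. Forward: a cis-2,3-disubstituted cyclopentanone (ring A precursor) and a 3-allylcyclopentenyllithium (ring B) are joined; epoxidation and ring expansion give the spiro[4.5]decanone; then methyl addition, side-chain growth from the allyl group, the enal through an eight-membered lactone, reduction, allylic oxidation and desilylation.
4. Stereochemistry: CBS reduction relayed by anti-hydroboration sets the chain-bearing carbon of ring A (kept in the shift); ligand-controlled copper hydride reduction sets the ring B carbon that carries the side chain, and this carbon steers the epoxide; the epoxide sets the spiro carbon and the secondary carbinol; the chair of the spiro ketone steers the methyl; the lactone ring fixes the Z enal; E1cB elimination and the Heck reaction give the E alkenes.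

Key step: step 11

Assumption: the sense of induction in steps 2 and 7 is assigned by analogy with simple 2-alkyl- and 3-alkylcyclopentenones; if a test reaction shows the opposite sense, the antipodal catalyst or ligand is used.

Abbreviations: TBS = tert-butyldimethylsilyl, TES = triethylsilyl, TBDPS = tert-butyldiphenylsilyl, DMP = Dess–Martin periodinane. Spiro compounds are numbered as spiro[4.5]decanes: C1 (CH–O, ring B), C2 (ring B carbon with the side chain), C5 (spiro), C6 (ring A carbon next to C5 bearing O), C9, C10 (ring A CH bearing the oxypropyl chain).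

**Route**

Step 1
Reactants: 1 tert-butyl(dimethyl)(prop-2-en-1-yloxy)silane; 2 2-iodocyclopent-2-en-1-one
Product: 4 2-[3-(TBS-oxy)propyl]cyclopent-2-en-1-one, via B-alkyl-9-BBN adduct 3 (not isolated)
Conditions: 9-BBN-H, THF, 0 °C to rt; then 2, PdCl2(dppf) (5 mol %), AsPh3, Cs2CO3, DMF/THF/H2O, rt
Reagents that add atoms: none
Why: Anti-Markovnikov hydroboration of the terminal alkene followed by B-alkyl Suzuki–Miyaura coupling with the α-iodoenone is a standard way to 2-alkylcycloalkenones; no stereocenter is formed.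

Step 2
Reactants: 4 2-[3-(TBS-oxy)propyl]cyclopent-2-en-1-one
Product: 5 (1R)-2-[3-(TBS-oxy)propyl]cyclopent-2-en-1-ol
Conditions: (S)-2-methyl-CBS-oxazaborolidine (10 mol %), BH3·THF, THF, −20 °C
Reagents that add atoms: none
Why: Corey–Bakshi–Shibata reduction with the substituted alkenyl carbon as the large group should give the (R)-allylic alcohol in high enantiomeric excess; this center relays its chirality in step 4 and is itself removed in step 23.

Step 3
Reactants: 5 (1R)-2-[3-(TBS-oxy)propyl]cyclopent-2-en-1-ol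
Product: 6 (1R)-2-[3-(TBS-oxy)propyl]-1-(TES-oxy)cyclopent-2-ene
Conditions: TESCl, imidazole, CH2Cl2, 0 °C
Reagents that add atoms: chlorotriethylsilane CC[Si](Cl)(CC)CC
Why: Silylation of a secondary allylic alcohol; the triethylsilyl ether can later be removed beside the TBDPS ether and the hindered secondary TBS ether.

Step 4
Reactants: 6 (1R)-2-[3-(TBS-oxy)propyl]-1-(TES-oxy)cyclopent-2-ene
Product: 8 (1R,2S,3R)-2-[3-(TBS-oxy)propyl]-3-(TES-oxy)cyclopentan-1-ol, via alkylborane 7 (not isolated)
Conditions: BH3·THF, THF, 0 °C to rt; then NaOH, H2O2, 0 °C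
Reagents that add atoms: hydrogen peroxide OO
Why: Syn hydroboration puts boron on the less substituted alkene carbon and both new bonds on the face opposite to the allylic silyloxy group, and oxidation with retention gives the alcohol; the new C–H bond sets the chain-bearing stereocenter with the chain cis to OTES.

Step 5
Reactants: 8 (1R,2S,3R)-2-[3-(TBS-oxy)propyl]-3-(TES-oxy)cyclopentan-1-ol
Product: 9 (2R,3R)-2-[3-(TBS-oxy)propyl]-3-(TES-oxy)cyclopentan-1-one
Conditions: DMP, NaHCO3, CH2Cl2, 0 °C to rt
Reagents that add atoms: none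
Why: Dess–Martin oxidation under buffered, non-basic conditions should give the ketone without epimerizing the α-stereocenter or eliminating the β-silyloxy group.

Step 6
Reactants: 10 3-ethoxycyclopent-2-en-1-one; 11 allylmagnesium bromide
Product: 13 3-(prop-2-en-1-yl)cyclopent-2-en-1-one, via bromomagnesium alkoxide adduct 12 (not isolated)
Conditions: THF, 0 °C; then 1 M HCl, 0 °C
Reagents that add atoms: none
Why: Stork–Danheiser transposition: 1,2-addition of the Grignard reagent to the vinylogous ester and acid hydrolysis with loss of ethanol give the 3-substituted enone.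

Step 7
Reactants: 13 3-(prop-2-en-1-yl)cyclopent-2-en-1-one
Product: 16 (3S)-3-(prop-2-en-1-yl)cyclopent-1-en-1-yl trifluoromethanesulfonate, via bis(enol) diphenylsilane 14 (not isolated), via lithium enolate 15 (not isolated)
Conditions: CuCl (5 mol %), NaOtBu (5 mol %), (R)-p-tol-BINAP (5 mol %), Ph2SiH2 (0.55 equiv), toluene, 0 °C; then MeLi, THF, 0 °C; then PhNTf2, −78 °C to rt
Reagents that add atoms: N-phenylbis(trifluoromethanesulfonimide) O=S(=O)(N(c1ccccc1)S(=O)(=O)C(F)(F)F)C(F)(F)F
Why: Copper hydride asymmetric conjugate reduction of a 3-alkylcyclopentenone delivers hydride to one face of the β-carbon under ligand control (this sets the ring B stereocenter) and leaves a silyl enol ether of fixed regiochemistry, which MeLi turns into the lithium enolate that is triflated on oxygen.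

Step 8
Reactants: 16 (3S)-3-(prop-2-en-1-yl)cyclopent-1-en-1-yl trifluoromethanesulfonate
Product: 17 trimethyl[(3S)-3-(prop-2-en-1-yl)cyclopent-1-en-1-yl]stannane
Conditions: Pd(PPh3)4 (5 mol %), Me3SnSnMe3, LiCl, THF, 65 °C
Reagents that add atoms: hexamethylditin C[Sn](C)(C)[Sn](C)(C)C
Why: Palladium-catalysed coupling of an enol triflate with hexamethylditin (Stille-type stannylation) gives the alkenylstannane without touching the stereocenter.

Step 9
Reactants: 17 trimethyl[(3S)-3-(prop-2-en-1-yl)cyclopent-1-en-1-yl]stannane; 9 (2R,3R)-2-[3-(TBS-oxy)propyl]-3-(TES-oxy)cyclopentan-1-one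
Product: 19 (1S,2R,3R)-1-[(3S)-3-allylcyclopent-1-en-1-yl]-2-[3-(TBS-oxy)propyl]-3-(TES-oxy)cyclopentan-1-ol (hydroxyl, chain and OTES on one face), via alkenyllithium 18 (not isolated)
Conditions: MeLi, THF, −78 to −40 °C; then 9 premixed with LaCl3·2LiCl, THF, −78 °C
Reagents that add atoms: none
Why: Tin–lithium exchange gives the alkenyllithium with the double bond fixed in place, and its 1,2-addition (the lanthanum salt curbs enolization and β-elimination) should occur on the ketone face opposite to the two cis substituents, which sets the carbinol with hydroxyl cis to the side chain.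

Step 10
Reactants: 19 tertiary allylic alcohol (as above)
Product: 20 ring B epoxide of 19, oxygen trans to the allyl group
Conditions: VO(acac)2 (5 mol %), tBuOOH, CH2Cl2, 0 °C
Reagents that add atoms: tert-butyl hydroperoxide CC(C)(C)OO
Why: Vanadium-catalysed epoxidation is directed by the tertiary allylic hydroxyl, so the remote terminal alkene is untouched, and oxygen should be delivered to the ring B face opposite to the allyl group on the adjacent ring carbon, which sets both epoxide carbons relative to that center.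

Step 11
Reactants: 20 ring B epoxide of 19
Product: 21 2-allyl-1-hydroxy-10-[3-(TBS-oxy)propyl]-9-(TES-oxy)spiro[4.5]decan-6-one (C1, C2, C5, C10 configured as in 42; 9-OTES cis to the C10 chain)
Conditions: ZnBr2 (30 mol %), CH2Cl2, 0 °C to rt
Reagents that add atoms: none
Why: ZnBr2 binds the tertiary hydroxyl and the epoxide oxygen as a five-membered chelate and ionizes the C–O bond at the fully substituted epoxide carbon while the anti-periplanar ring A bond shifts to that carbon in a concerted semipinacol rearrangement (the Lewis-acid rearrangement of tertiary α-hydroxy epoxides to β-hydroxy ketones), so the cyclopentanol becomes a cyclohexanone. No ring is closed by cyclization: ring A grows from five to six members by the 1,2-shift, driven by release of epoxide strain and formation of the C=O bond. The spiro carbon is formed with inversion because the migrating carbon enters anti to the leaving oxygen; the secondary carbinol carbon keeps the epoxide oxygen and so ends cis to the new carbonyl carbon and trans to the migrated carbon; the migrating carbon keeps its configuration. The step needs the chain-bearing ring A carbon, not the ring A CH2, to migrate: with the carbinol configuration from step 9, the chelated rotamer places the chain-bearing carbon anti to the breaking bond and the CH2 in the open sector, while CH2 migration would force the bulky carbon into the narrow sector between epoxide oxygen and ring carbon. The chain-bearing carbon is also the more substituted one, and its silyloxy neighbour is only a weak brake. Opening at the secondary epoxide carbon or a hydride shift is not expected, because only the tertiary carbon is flanked by the carbinol oxygen that pushes the shift.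

Step 12
Reactants: 21 β-hydroxy spiro ketone (as above)
Product: 22 2-allyl-1-(TBS-oxy)-10-[3-(TBS-oxy)propyl]-9-(TES-oxy)spiro[4.5]decan-6-one
Conditions: TBSOTf, 2,6-lutidine, CH2Cl2, −78 °C
Reagents that add atoms: tert-butyldimethylsilyl trifluoromethanesulfonate CC(C)(C)[Si](C)(C)OS(=O)(=O)C(F)(F)F
Why: Silyl triflate with 2,6-lutidine silylates the hindered secondary alcohol at low temperature and blocks retro-aldol cleavage in the next step.

Step 13
Reactants: 22 silylated spiro ketone (as above)
Product: 23 2-allyl-6-methyl-1-(TBS-oxy)-10-[3-(TBS-oxy)propyl]-9-(TES-oxy)spiro[4.5]decan-6-ol (6-OH cis to the C10 chain)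
Conditions: MeMgBr, LaCl3·2LiCl, THF, −78 to 0 °C
Reagents that add atoms: methylmagnesium bromide C[Mg]Br
Why: Grignard 1,2-addition promoted by the lanthanum salt should bring the methyl in from the ring A face opposite to the C10 chain, because in one chair the axial chain is 1,3-diaxial to the carbonyl and in the other chair the same face is the one away from the axial oxygenated ring B carbon, so both chairs lead to the tertiary alcohol with hydroxyl cis to the chain.

Step 14
Reactants: 23 tertiary alcohol (as above)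
Product: 24 methyl 2-[6-hydroxy-6-methyl-1-(TBS-oxy)-10-[3-(TBS-oxy)propyl]-9-(TES-oxy)spiro[4.5]decan-2-yl]acetate
Conditions: O3, NaOH (2.5 M in MeOH), CH2Cl2, −78 °C
Reagents that add atoms: ozone [O-][O+]=O; methanol CO
Why: Ozonolysis in methanolic NaOH converts the only alkene, the terminal allyl group, directly into the one-carbon-shorter methyl ester through ozone oxidation of the methyl hemiacetal of the intermediate aldehyde.

Step 15
Reactants: 25 6-methylhept-5-en-2-one
Product: 27 6-methylhepta-1,5-dien-2-yl trifluoromethanesulfonate, via lithium enolate 26 (not isolated)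
Conditions: LiN(iPr)2, THF, −78 °C; then PhNTf2, −78 °C to rt
Reagents that add atoms: N-phenylbis(trifluoromethanesulfonimide) O=S(=O)(N(c1ccccc1)S(=O)(=O)C(F)(F)F)C(F)(F)F
Why: Kinetic deprotonation of the methyl ketone at the methyl group and O-triflation of the less substituted enolate give the 1,1-disubstituted enol triflate.

Step 16
Reactants: 27 6-methylhepta-1,5-dien-2-yl trifluoromethanesulfonate; 28 prop-2-enal
Product: 29 (2E)-8-methyl-4-methylidenenona-2,7-dienal
Conditions: Pd(OAc)2 (5 mol %), PPh3, Et3N, DMF, 60 °C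
Reagents that add atoms: none
Why: Heck reaction of the enol triflate with acrolein; syn insertion and syn β-hydride elimination give the (E)-dienal.

Step 17
Reactants: 24 methyl ester (as above); 29 (2E)-8-methyl-4-methylidenenona-2,7-dienal
Product: 31 methyl (4E)-3-hydroxy-10-methyl-6-methylidene-2-[spiro core of 24]undeca-4,9-dienoate (mixture at C2 and C3), via dilithium ester enolate 30 (not isolated)
Conditions: LiN(iPr)2 (2.2 equiv), THF, −78 °C; then 29, −78 °C
Reagents that add atoms: none
Why: Aldol addition of the lithium ester enolate (the second equivalent of base takes the tertiary hydroxyl proton) to the aldehyde carbonyl of the dienal at low temperature; the two new stereocenters are lost in the next step.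

Step 18
Reactants: 31 aldol adduct (as above)
Product: 33 methyl (2E,4E)-10-methyl-6-methylidene-2-[spiro core of 24]undeca-2,4,9-trienoate, via allylic acetate 32 (not isolated)
Conditions: Ac2O, DMAP, Et3N, CH2Cl2, 0 °C; then DBU, rt
Reagents that add atoms: none
Why: Selective acetylation of the secondary allylic alcohol and base-induced E1cB elimination through the ester enolate should give the thermodynamically preferred (E)-2-substituted trienoate with the dienyl group trans to the ester.

Step 19
Reactants: 33 trienoate (as above)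
Product: 34 (2E,4E)-10-methyl-6-methylidene-2-[spiro core of 24]undeca-2,4,9-trien-1-ol
Conditions: iBu2AlH, CH2Cl2, −78 °C
Reagents that add atoms: none
Why: 1,2-Reduction of the conjugated ester with iBu2AlH at low temperature gives the primary allylic alcohol and leaves the silyl ethers.

Step 20
Reactants: 34 trienol (as above)
Product: 35 TBDPS ether of 34
Conditions: TBDPSCl, imidazole, CH2Cl2, 0 °C to rt
Reagents that add atoms: tert-butyl(chloro)diphenylsilane CC(C)(C)[Si](Cl)(c1ccccc1)c1ccccc1
Why: Silylation of the primary allylic alcohol with a group that survives step 21 and keeps this alcohol out of the acylation, reduction and oxidation steps 22, 25 and 26.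

Step 21
Reactants: 35 TBDPS ether (as above)
Product: 36 diol with free 3-hydroxypropyl chain and free C9 hydroxyl (C1-OTBS and side-chain OTBDPS kept)
Conditions: HF·pyridine, pyridine, THF, 0 °C
Reagents that add atoms: none
Why: Buffered HF·pyridine cleaves the primary TBS ether and the secondary TES ether much faster than the TBDPS ether and the neopentyl-type secondary TBS ether.

Step 22
Reactants: 36 diol (as above)
Product: 37 2-(diethoxyphosphoryl)propanoate of the primary alcohol of 36
Conditions: 2-(diethoxyphosphoryl)propanoic acid, EDC·HCl, DMAP (cat.), CH2Cl2, 0 °C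
Reagents that add atoms: 2-(diethoxyphosphoryl)propanoic acid CCOP(=O)(OCC)C(C)C(=O)O
Why: Carbodiimide (Steglich-type) esterification is selective for the primary alcohol over the hindered secondary and tertiary hydroxyls and attaches the phosphonate for intramolecular delivery.

Step 23
Reactants: 37 phosphonopropanoate (as above)
Product: 38 C9 ketone of 37
Conditions: DMP, NaHCO3, CH2Cl2, 0 °C to rt
Reagents that add atoms: none
Why: Dess–Martin oxidation of the only remaining secondary alcohol gives the ring A ketone; the tertiary alcohol is inert.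

Step 24
Reactants: 38 keto phosphonate (as above)
Product: 39 eight-membered α,β-unsaturated lactone fused to ring A at C9–C10 (tetrasubstituted alkene, lactone carbonyl cis to C10)
Conditions: LiCl, iPr2NEt, MeCN (0.002 M), rt to 60 °C
Reagents that add atoms: none
Why: Intramolecular Horner–Wadsworth–Emmons reaction under Masamune–Roush conditions at high dilution closes the eight-membered lactone, whose ring can hold only the cis arrangement of ester carbonyl and C10, which fixes the alkene geometry, and the mild amine base should spare the α-stereocenter.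

Step 25
Reactants: 39 lactone (as above)
Product: 40 diol: Z-configured allylic alcohol at the exocyclic alkene and free 3-hydroxypropyl chain
Conditions: iBu2AlH, CH2Cl2, −78 to 0 °C
Reagents that add atoms: none
Why: iBu2AlH reduces the lactone to the diol, which frees the hydroxypropyl chain and the allylic alcohol of the future enal without touching the alkene geometry.

Step 26
Reactants: 40 diol (as above)
Product: 41 bis-silylated enal (1-OTBS, side-chain OTBDPS)
Conditions: MnO2, CH2Cl2, rt
Reagents that add atoms: none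
Why: MnO2 oxidizes only the free allylic primary alcohol; the saturated primary, tertiary and silylated hydroxyls remain.

Step 27
Reactants: 41 bis-silylated enal (as above)
Product: 42 target CNP0246965.1
Conditions: Bu4NF, AcOH, THF, rt to 40 °C
Reagents that add atoms: none
Why: Fluoride buffered with acetic acid removes both silyl ethers without base-induced change of the enal or the trienyl alcohol.

**Compound list**

1 | tert-butyl(dimethyl)(prop-2-en-1-yloxy)silane | C=CCO[Si](C)(C)C(C)(C)C | starting material
2 | 2-iodocyclopent-2-en-1-one | O=C1CCC=C1I | starting material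
3 | 9-[3-(TBS-oxy)propyl]-9-borabicyclo[3.3.1]nonane | CC(C)(C)[Si](C)(C)OCCCB1C2CCCC1CCC2 | intermediate
4 | 2-[3-(TBS-oxy)propyl]cyclopent-2-en-1-one | O=C1CCC=C1CCCO[Si](C)(C)C(C)(C)C | intermediate
5 | (1R)-2-[3-(TBS-oxy)propyl]cyclopent-2-en-1-ol | O[C@@H]1CCC=C1CCCO[Si](C)(C)C(C)(C)C | intermediate
6 | (1R)-2-[3-(TBS-oxy)propyl]-1-(TES-oxy)cyclopent-2-ene | CC[Si](CC)(CC)O[C@@H]1CCC=C1CCCO[Si](C)(C)C(C)(C)C | intermediate
7 | alkylborane from 6 (BH2 trans to OTES on the ring carbon remote from it) | B[C@@H]1CC[C@@H](O[Si](CC)(CC)CC)[C@H]1CCCO[Si](C)(C)C(C)(C)C | intermediate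
8 | (1R,2S,3R)-2-[3-(TBS-oxy)propyl]-3-(TES-oxy)cyclopentan-1-ol | O[C@@H]1CC[C@@H](O[Si](CC)(CC)CC)[C@H]1CCCO[Si](C)(C)C(C)(C)C | intermediate
9 | (2R,3R)-2-[3-(TBS-oxy)propyl]-3-(TES-oxy)cyclopentan-1-one (cis) | O=C1CC[C@@H](O[Si](CC)(CC)CC)[C@H]1CCCO[Si](C)(C)C(C)(C)C | intermediate
10 | 3-ethoxycyclopent-2-en-1-one | CCOC1=CC(=O)CC1 | starting material
11 | allylmagnesium bromide | C=CC[Mg]Br | starting material
12 | bromomagnesium 1-allyl-3-ethoxycyclopent-2-en-1-olate | C=CCC1(O[Mg]Br)CCC(OCC)=C1 | intermediate
13 | 3-(prop-2-en-1-yl)cyclopent-2-en-1-one | C=CCC1=CC(=O)CC1 | intermediate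
14 | bis{[(3S)-3-allylcyclopent-1-en-1-yl]oxy}diphenylsilane | C=CC[C@@H]1CCC(=C1)O[Si](c1ccccc1)(c1ccccc1)OC1=C[C@H](CC=C)CC1 | intermediate
15 | lithium (3S)-3-allylcyclopent-1-en-1-olate | C=CC[C@@H]1CCC(=C1)O[Li] | intermediate
16 | (3S)-3-(prop-2-en-1-yl)cyclopent-1-en-1-yl trifluoromethanesulfonate | C=CC[C@@H]1CCC(OS(=O)(=O)C(F)(F)F)=C1 | intermediate
17 | trimethyl[(3S)-3-(prop-2-en-1-yl)cyclopent-1-en-1-yl]stannane | C=CC[C@@H]1CCC([Sn](C)(C)C)=C1 | intermediate
18 | [(3S)-3-(prop-2-en-1-yl)cyclopent-1-en-1-yl]lithium | C=CC[C@@H]1CCC([Li])=C1 | intermediate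
19 | (1S,2R,3R)-1-[(3S)-3-allylcyclopent-1-en-1-yl]-2-[3-(TBS-oxy)propyl]-3-(TES-oxy)cyclopentan-1-ol | C=CC[C@@H]1CCC(=C1)[C@]2(O)CC[C@@H](O[Si](CC)(CC)CC)[C@H]2CCCO[Si](C)(C)C(C)(C)C | intermediate
20 | ring B epoxide of 19, oxygen trans to allyl | C=CC[C@@H]1CC[C@@]2([C@]3(O)CC[C@@H](O[Si](CC)(CC)CC)[C@H]3CCCO[Si](C)(C)C(C)(C)C)O[C@@H]12 | intermediate
21 | 2-allyl-1-hydroxy-10-[3-(TBS-oxy)propyl]-9-(TES-oxy)spiro[4.5]decan-6-one | C=CC[C@@H]1CC[C@]2([C@H](CCCO[Si](C)(C)C(C)(C)C)[C@H](O[Si](CC)(CC)CC)CCC2=O)[C@H]1O | intermediate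
22 | 1-O-TBS ether of 21 | C=CC[C@@H]1CC[C@]2([C@H](CCCO[Si](C)(C)C(C)(C)C)[C@H](O[Si](CC)(CC)CC)CCC2=O)[C@H]1O[Si](C)(C)C(C)(C)C | intermediate
23 | 2-allyl-6-methyl-1-(TBS-oxy)-10-[3-(TBS-oxy)propyl]-9-(TES-oxy)spiro[4.5]decan-6-ol | C=CC[C@@H]1CC[C@]2([C@H](CCCO[Si](C)(C)C(C)(C)C)[C@H](O[Si](CC)(CC)CC)CC[C@]2(C)O)[C@H]1O[Si](C)(C)C(C)(C)C | intermediate
24 | methyl 2-(spirodecan-2-yl)acetate from 23 | COC(=O)C[C@@H]1CC[C@]2([C@H](CCCO[Si](C)(C)C(C)(C)C)[C@H](O[Si](CC)(CC)CC)CC[C@]2(C)O)[C@H]1O[Si](C)(C)C(C)(C)C | intermediate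
25 | 6-methylhept-5-en-2-one | CC(=O)CCC=C(C)C | starting material
26 | lithium 6-methylhepta-1,5-dien-2-olate | C=C(O[Li])CCC=C(C)C | intermediate
27 | 6-methylhepta-1,5-dien-2-yl trifluoromethanesulfonate | C=C(OS(=O)(=O)C(F)(F)F)CCC=C(C)C | intermediate
28 | prop-2-enal (acrolein) | C=CC=O | starting material
29 | (2E)-8-methyl-4-methylidenenona-2,7-dienal | O=C/C=C/C(=C)CCC=C(C)C | intermediate
30 | dilithium salt of 24 (ester enolate and tertiary alkoxide) | COC(O[Li])=C[C@@H]1CC[C@]2([C@H](CCCO[Si](C)(C)C(C)(C)C)[C@H](O[Si](CC)(CC)CC)CC[C@]2(C)O[Li])[C@H]1O[Si](C)(C)C(C)(C)C | intermediate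
31 | aldol adduct, methyl (4E)-3-hydroxy-2-(spirodecan-2-yl)undeca-4,9-dienoate | C=C(/C=C/C(O)C(C(=O)OC)[C@@H]1CC[C@]2([C@H](CCCO[Si](C)(C)C(C)(C)C)[C@H](O[Si](CC)(CC)CC)CC[C@]2(C)O)[C@H]1O[Si](C)(C)C(C)(C)C)CCC=C(C)C | intermediate
32 | 3-O-acetate of 31 | C=C(/C=C/C(OC(C)=O)C(C(=O)OC)[C@@H]1CC[C@]2([C@H](CCCO[Si](C)(C)C(C)(C)C)[C@H](O[Si](CC)(CC)CC)CC[C@]2(C)O)[C@H]1O[Si](C)(C)C(C)(C)C)CCC=C(C)C | intermediate
33 | methyl (2E,4E)-trienoate | C=C(/C=C/C=C(/C(=O)OC)[C@@H]1CC[C@]2([C@H](CCCO[Si](C)(C)C(C)(C)C)[C@H](O[Si](CC)(CC)CC)CC[C@]2(C)O)[C@H]1O[Si](C)(C)C(C)(C)C)CCC=C(C)C | intermediate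
34 | (2E,4E)-trienol | C=C(/C=C/C=C(/CO)[C@@H]1CC[C@]2([C@H](CCCO[Si](C)(C)C(C)(C)C)[C@H](O[Si](CC)(CC)CC)CC[C@]2(C)O)[C@H]1O[Si](C)(C)C(C)(C)C)CCC=C(C)C | intermediate
35 | TBDPS ether of 34 | C=C(/C=C/C=C(/CO[Si](c3ccccc3)(c4ccccc4)C(C)(C)C)[C@@H]1CC[C@]2([C@H](CCCO[Si](C)(C)C(C)(C)C)[C@H](O[Si](CC)(CC)CC)CC[C@]2(C)O)[C@H]1O[Si](C)(C)C(C)(C)C)CCC=C(C)C | intermediate
36 | diol (free hydroxypropyl and C9-OH) | C=C(/C=C/C=C(/CO[Si](c3ccccc3)(c4ccccc4)C(C)(C)C)[C@@H]1CC[C@]2([C@H](CCCO)[C@H](O)CC[C@]2(C)O)[C@H]1O[Si](C)(C)C(C)(C)C)CCC=C(C)C | intermediate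
37 | 2-(diethoxyphosphoryl)propanoate of 36 | C=C(/C=C/C=C(/CO[Si](c3ccccc3)(c4ccccc4)C(C)(C)C)[C@@H]1CC[C@]2([C@H](CCCOC(=O)C(C)P(=O)(OCC)OCC)[C@H](O)CC[C@]2(C)O)[C@H]1O[Si](C)(C)C(C)(C)C)CCC=C(C)C | intermediate
38 | C9 ketone of 37 | C=C(/C=C/C=C(/CO[Si](c3ccccc3)(c4ccccc4)C(C)(C)C)[C@@H]1CC[C@]2([C@H](CCCOC(=O)C(C)P(=O)(OCC)OCC)C(=O)CC[C@]2(C)O)[C@H]1O[Si](C)(C)C(C)(C)C)CCC=C(C)C | intermediate
39 | eight-membered unsaturated lactone | C=C(/C=C/C=C(/CO[Si](c4ccccc4)(c5ccccc5)C(C)(C)C)[C@@H]1CC[C@]2([C@@H]3CCCOC(=O)/C(C)=C3/CC[C@]2(C)O)[C@H]1O[Si](C)(C)C(C)(C)C)CCC=C(C)C | intermediate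
40 | diol (Z allylic alcohol and hydroxypropyl chain) | C=C(/C=C/C=C(/CO[Si](c3ccccc3)(c4ccccc4)C(C)(C)C)[C@@H]1CC[C@]2([C@H](CCCO)/C(=C(/C)CO)CC[C@]2(C)O)[C@H]1O[Si](C)(C)C(C)(C)C)CCC=C(C)C | intermediate
41 | bis-silylated enal | C=C(/C=C/C=C(/CO[Si](c3ccccc3)(c4ccccc4)C(C)(C)C)[C@@H]1CC[C@]2([C@H](CCCO)/C(=C(/C)C=O)CC[C@]2(C)O)[C@H]1O[Si](C)(C)C(C)(C)C)CCC=C(C)C | intermediate
42 | CNP0246965.1 | C=C(/C=C/C=C(/CO)[C@@H]1CC[C@]2([C@H](CCCO)/C(=C(/C)C=O)CC[C@]2(C)O)[C@H]1O)CCC=C(C)C | target

**Count and risks**

Total: 27 steps. Longest linear sequence: 22 steps (steps 1–5, 9–14, 17–27).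

Most likely to fail:

Step 24. The eight-membered ring must close onto a hindered ketone; slow closure would let intermolecular olefination (oligomers) and base-induced epimerization next to the ketone compete. Fallback, from 36 back to 39: the primary hydroxyl of 36 is acylated with 2-bromopropanoyl bromide (pyridine, CH2Cl2, −40 °C) to the 2-bromopropanoate F1; Dess–Martin oxidation gives the bromo keto ester F2; samarium diiodide (THF, high dilution, −78 to 0 °C) closes the ring by an intramolecular Reformatsky addition to the β-hydroxy lactone F3; MsCl, Et3N and DMAP give the tertiary mesylate F4, and DBU in the same flask eliminates through the lactone enolate to 39, whose geometry is again fixed by the ring.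

Step 11. The activated epoxide may be diverted to proton loss or hydride shift, or a silyl ether may be lost to the Lewis acid, before the ring A bond migrates. Fallback, from 19 back to 21 (it replaces steps 10 and 11): OsO4 (cat.) with N-methylmorpholine N-oxide in acetone/H2O dihydroxylates the trisubstituted alkene on the face opposite to the allyl group to the triol F5; trimethyl orthoformate with pyridinium p-toluenesulfonate ties the cis-diol up as the cyclic orthoformate F6; BF3·OEt2 (CH2Cl2, −78 °C) ionizes the orthoester, the tertiary C–O bond breaks with the same anti 1,2-shift, and the secondary oxygen stays as the formate F7; K2CO3 in MeOH removes the formyl group to give 21.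

Step 10. Facial selectivity may be poor, because the hydroxyl-directing carbinol center and the allyl group need not favour the same face. Fallback, from 19 back to 20: Shi epoxidation with the fructose-derived chiral ketone (the antipode matched to the substrate), KHSO5 (as its triple salt 2KHSO5·KHSO4·K2SO4), K2CO3, MeCN/dimethoxymethane/buffer, 0 °C. Reagent control by the chiral dioxirane replaces hydroxyl direction, the terminal alkene is inert under these conditions, and no new compound is made.

**Further compounds**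

F1 | step 24 | 2-bromopropanoate of the primary alcohol of 36 | C=C(/C=C/C=C(/CO[Si](c3ccccc3)(c4ccccc4)C(C)(C)C)[C@@H]1CC[C@]2([C@H](CCCOC(=O)C(C)Br)[C@H](O)CC[C@]2(C)O)[C@H]1O[Si](C)(C)C(C)(C)C)CCC=C(C)C
F2 | step 24 | C9 ketone of F1 | C=C(/C=C/C=C(/CO[Si](c3ccccc3)(c4ccccc4)C(C)(C)C)[C@@H]1CC[C@]2([C@H](CCCOC(=O)C(C)Br)C(=O)CC[C@]2(C)O)[C@H]1O[Si](C)(C)C(C)(C)C)CCC=C(C)C
F3 | step 24 | eight-membered β-hydroxy lactone | C=C(/C=C/C=C(/CO[Si](c4ccccc4)(c5ccccc5)C(C)(C)C)[C@@H]1CC[C@]2([C@@H]3CCCOC(=O)C(C)C3(O)CC[C@]2(C)O)[C@H]1O[Si](C)(C)C(C)(C)C)CCC=C(C)C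
F4 | step 24 | tertiary mesylate of F3 | C=C(/C=C/C=C(/CO[Si](c4ccccc4)(c5ccccc5)C(C)(C)C)[C@@H]1CC[C@]2([C@@H]3CCCOC(=O)C(C)C3(OS(C)(=O)=O)CC[C@]2(C)O)[C@H]1O[Si](C)(C)C(C)(C)C)CCC=C(C)C
F5 | step 11 | triol from cis-dihydroxylation of 19 (both new hydroxyls trans to allyl) | C=CC[C@@H]1CC[C@](O)([C@]2(O)CC[C@@H](O[Si](CC)(CC)CC)[C@H]2CCCO[Si](C)(C)C(C)(C)C)[C@H]1O
F6 | step 11 | cyclic methyl orthoformate of the cis-diol of F5 | C=CC[C@@H]1CC[C@]2(OC(OC)O[C@@H]12)[C@]3(O)CC[C@@H](O[Si](CC)(CC)CC)[C@H]3CCCO[Si](C)(C)C(C)(C)C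
F7 | step 11 | 1-O-formate of 21 | C=CC[C@@H]1CC[C@]2([C@H](CCCO[Si](C)(C)C(C)(C)C)[C@H](O[Si](CC)(CC)CC)CCC2=O)[C@H]1OC=O
F0 | step 10 | none | none
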